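**Retrosynthetic overview**
1. Target ⇒ cut the C6–CH2–C3' methylene bridge (Mannich/Michael union): (4R)-2-butanoyl-4-methyl-4-prenylcyclohexane-1,3,5-trione (enol form) + 2,4-dihydroxy-6-methoxybutyrophenone + a one-carbon unit.
2. Trione ring (the only ring formed; the arene is bought) ⇒ Claisen ring closure of a triketide ester ⇒ heptane-2,4-dione dianion + (R)-methyl hydrogen 2-methyl-2-prenylmalonate (acid arm becomes C5/C6, ester arm becomes C3/C2).
3. Key disconnection, the ester C–O bond of that half ester ⇒ enantioselective desymmetrising methanolysis of prochiral 5-methyl-5-prenyl Meldrum's acid; this sets the only stereocentre.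
4. Meldrum's acid ⇒ 5-methyl Meldrum's acid + prenyl bromide; aryl ketone ⇒ 5-methoxyresorcinol + butanenitrile (Hoesch).

Assumption: the target is handled as the drawn enol tautomer of a β-triketone (4R refers to it), and the catalyst in step 2 is the pseudo-enantiomer that gives the (R)-acid.

**Step 1**
Reactants: 1 2,2,5-trimethyl-1,3-dioxane-4,6-dione (5-methyl Meldrum's acid); 2 1-bromo-3-methylbut-2-ene (prenyl bromide)
Product: 3 2,2,5-trimethyl-5-(3-methylbut-2-en-1-yl)-1,3-dioxane-4,6-dione
Conditions: K2CO3 (1.5 equiv), DMF, rt, 12 h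
Reagents that add atoms: none
Why: SN2 C-alkylation of the soft Meldrum's acid enolate (pKa about 5–7) by a primary allylic bromide; C5 of 3 is prochiral, so no stereocentre is formed yet.

**Step 2**
Reactants: 3 2,2,5-trimethyl-5-(3-methylbut-2-en-1-yl)-1,3-dioxane-4,6-dione
Product: 4 (2R)-2-(methoxycarbonyl)-2,5-dimethylhex-4-enoic acid
Conditions: MeOH (10 equiv), 3,5-bis(trifluoromethyl)phenyl squaramide of either 9-amino(9-deoxy)epi-quinine or 9-amino(9-deoxy)epi-quinidine (10 mol%, pseudo-enantiomer chosen for 2R), MTBE, rt, 48 h; dil. HCl wash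
Reagents that add atoms: methanol (CO)
Why: Proposed new method: the two lactone carbonyls of the boat-shaped acylal 3 are enantiotopic and about as electrophilic as those of a cyclic anhydride, so a bifunctional cinchona squaramide should hold the dicarbonyl unit by its two N–H bonds while the quinuclidine delivers methanol by general-base catalysis to one carbonyl only (methyl versus prenyl discrimination at C5), and the adduct then opens irreversibly with loss of acetone, so this C–O bond formation fixes the quaternary centre as (R); the closest known reaction type is the cinchona-catalysed enantioselective alcoholysis (desymmetrisation) of meso and prochiral cyclic anhydrides, which has not been shown for 5,5-disubstituted Meldrum's acids.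

**Step 3**
Reactants: 4 (2R)-2-(methoxycarbonyl)-2,5-dimethylhex-4-enoic acid; 5 heptane-2,4-dione
Product: 8 (4R)-2-butanoyl-3,5-dihydroxy-4-methyl-4-(3-methylbut-2-en-1-yl)cyclohexa-2,5-dien-1-one, via acid chloride 6 (not isolated), via triketo ester 7 (not isolated)
Conditions: (i) (COCl)2, cat. DMF, CH2Cl2, 0 °C, then evaporate; (ii) 5 (2.2 equiv), LDA (4.4 equiv, commercial solution), THF, −78 → 0 °C, then add 6, −78 °C → rt; (iii) 45 °C, 3 h; cold 1 M HCl
Reagents that add atoms: none
Why: Harris-type γ-acylation of the β-diketone dianion at its methyl-derived terminal carbon by the acid chloride (far more electrophilic than the neopentyl methyl ester), then Claisen (Dieckmann-type) closure of C6 of the triketide on that ester; the quaternary centre is untouched, and the acid chloride/ester difference made in step 2 decides which arm carries the butanoyl group, giving (4R)-8.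

**Step 4**
Reactants: 9 5-methoxybenzene-1,3-diol (5-methoxyresorcinol); 10 butanenitrile
Product: 12 1-(2,4-dihydroxy-6-methoxyphenyl)butan-1-one, via ketiminium chloride 11 (not isolated)
Conditions: ZnCl2 (0.3 equiv), HCl (g), Et2O, 0 °C → rt, 24 h; then H2O, 100 °C, 1 h; chromatography
Reagents that add atoms: water (O)
Why: Houben–Hoesch acylation at C4 (para to one OH, ortho to the other, two equivalent sites) gives the ketiminium salt, which water hydrolyses to the ketone; the minor symmetrical 2,6-dihydroxy-4-methoxy isomer (two chelated OH, much less polar) is removed by chromatography.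

**Step 5**
Reactants: 8 (4R)-2-butanoyl-3,5-dihydroxy-4-methyl-4-(3-methylbut-2-en-1-yl)cyclohexa-2,5-dien-1-one; 12 1-(2,4-dihydroxy-6-methoxyphenyl)butan-1-one
Product: 15 (4R)-2-butanoyl-6-[(3-butanoyl-2,6-dihydroxy-4-methoxyphenyl)methyl]-3,5-dihydroxy-4-methyl-4-(3-methylbut-2-en-1-yl)cyclohexa-2,5-dien-1-one, via Mannich base 13 (not isolated), via methylene trione 14 (not isolated)
Conditions: (i) CH2=NMe2+ I− (1.0 equiv), Et3N (1.0 equiv), MeCN, 0 °C → rt, 1 h; (ii) 12 (2.0 equiv), 70 °C, 6 h; dil. citric acid
Reagents that add atoms: N,N-dimethylmethyleneiminium iodide, Eschenmoser's salt (C=[N+](C)C.[I-])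
Why: Mannich reaction at C6, the only free nucleophilic carbon of 8, then thermal loss of dimethylamine gives the exo-methylene trione, which is trapped by Friedel–Crafts-type Michael addition of C3 of 12 (between the two hydroxyls); no stereocentre is formed and C4 is not involved.

**Compound list**
1 | 2,2,5-trimethyl-1,3-dioxane-4,6-dione | CC1C(=O)OC(C)(C)OC1=O | starting material
2 | 1-bromo-3-methylbut-2-ene | CC(C)=CCBr | starting material
3 | 2,2,5-trimethyl-5-(3-methylbut-2-en-1-yl)-1,3-dioxane-4,6-dione | CC(C)=CCC1(C)C(=O)OC(C)(C)OC1=O | intermediate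
4 | (2R)-2-(methoxycarbonyl)-2,5-dimethylhex-4-enoic acid | COC(=O)[C@](C)(CC=C(C)C)C(=O)O | intermediate
5 | heptane-2,4-dione | CCCC(=O)CC(C)=O | starting material
6 | methyl (2S)-2-(chlorocarbonyl)-2,5-dimethylhex-4-enoate (same spatial arrangement as 4; descriptor changes with CIP priority) | COC(=O)[C@](C)(CC=C(C)C)C(Cl)=O | intermediate
7 | methyl (2R)-2-methyl-2-(3-methylbut-2-en-1-yl)-3,5,7-trioxodecanoate | COC(=O)[C@](C)(CC=C(C)C)C(=O)CC(=O)CC(=O)CCC | intermediate
8 | (4R)-2-butanoyl-3,5-dihydroxy-4-methyl-4-(3-methylbut-2-en-1-yl)cyclohexa-2,5-dien-1-one | CCCC(=O)C1=C(O)[C@](C)(CC=C(C)C)C(O)=CC1=O | intermediate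
9 | 5-methoxybenzene-1,3-diol | COc1cc(O)cc(O)c1 | starting material
10 | butanenitrile | CCCC#N | starting material
11 | 1-(2,4-dihydroxy-6-methoxyphenyl)butan-1-iminium chloride | CCCC(=[NH2+])c1c(O)cc(O)cc1OC.[Cl-] | intermediate
12 | 1-(2,4-dihydroxy-6-methoxyphenyl)butan-1-one | CCCC(=O)c1c(O)cc(O)cc1OC | intermediate
13 | (4R)-2-butanoyl-6-[(dimethylamino)methyl]-3,5-dihydroxy-4-methyl-4-(3-methylbut-2-en-1-yl)cyclohexa-2,5-dien-1-one | CCCC(=O)C1=C(O)[C@](C)(CC=C(C)C)C(O)=C(CN(C)C)C1=O | intermediate
14 | (4S)-2-butanoyl-3-hydroxy-4-methyl-6-methylidene-4-(3-methylbut-2-en-1-yl)cyclohex-2-ene-1,5-dione (same spatial arrangement as 8; descriptor changes with CIP priority) | CCCC(=O)C1=C(O)[C@](C)(CC=C(C)C)C(=O)C(=C)C1=O | intermediate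
15 | (4R)-2-butanoyl-6-[(3-butanoyl-2,6-dihydroxy-4-methoxyphenyl)methyl]-3,5-dihydroxy-4-methyl-4-(3-methylbut-2-en-1-yl)cyclohexa-2,5-dien-1-one | CCCC(=O)C1=C(O)[C@](C)(CC=C(C)C)C(O)=C(Cc2c(O)cc(OC)c(C(=O)CCC)c2O)C1=O | target

**Totals**
Total step count: 5. Longest linear sequence: 4 steps (1 → 2 → 3 → 5); step 4 is the side branch.

**Steps most likely to fail**

Step 2 (the proposed new desymmetrisation) may be slow or give modest ee, because methyl and prenyl must be told apart at a quaternary carbon. The fallback uses known chemistry, sets out from 3 and returns at 4. Compound 3 is opened with NaOMe in MeOH at rt to racemic 2-(methoxycarbonyl)-2,5-dimethylhex-4-enoic acid F1. This is resolved by crystallising (S)-1-phenylethylammonium (2R)-2-(methoxycarbonyl)-2,5-dimethylhex-4-enoate F2 (taken from the crystals or, if the other diastereomer is less soluble, from the mother liquor), and dilute HCl then liberates 4. The same salt crystallisation also serves to raise the ee of catalytically made 4.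

Step 3 may suffer from partial dianion formation at C5 of 5 instead of the methyl group (this gives an isomeric 2-acetyl-6-ethyl trione), from O-acylation, or from incomplete Claisen closure (enol-lactone formation). The fallback reverses the order of the two C–C bonds, so it needs the antipodal half ester; it sets out from 3 and returns at 8. Compound 3 is opened with the pseudo-enantiomer of the catalyst chosen in step 2 (or via the resolution with the (R)-amine) to (2S)-2-(methoxycarbonyl)-2,5-dimethylhex-4-enoic acid F3. Oxalyl chloride converts this to methyl (2R)-2-(chlorocarbonyl)-2,5-dimethylhex-4-enoate F4. C-acylation of 5 at its central carbon (MgCl2, pyridine, CH2Cl2) gives methyl (2S)-4-acetyl-2-methyl-2-(3-methylbut-2-en-1-yl)-3,5-dioxooctanoate F5. LiHMDS in THF then closes the ring by Dieckmann-type attack of the acetyl methyl group on the ester to give 8.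

Step 5 may give some attack at C5 of 12 (between OH and OMe) and some methylene-bis homodimer of 8. The fallback puts the electrophile on the aromatic half, so that regiochemistry is fixed and checked before the union; it sets out from 12 and returns at 15. Compound 12 is treated with Eschenmoser's salt to give 1-{3-[(dimethylamino)methyl]-2,4-dihydroxy-6-methoxyphenyl}butan-1-one F6, which is purified as the single C3 regioisomer (HMBC). Heating F6 with 8 in dioxane releases dimethylamine and forms the ortho-quinone methide 4-butanoyl-5-hydroxy-3-methoxy-6-methylidenecyclohexa-2,4-dien-1-one F7, which is captured by C6 of 8 to give 15.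

**Further compounds**
F1 | step 2 | racemic 2-(methoxycarbonyl)-2,5-dimethylhex-4-enoic acid | COC(=O)C(C)(CC=C(C)C)C(=O)O
F2 | step 2 | (S)-1-phenylethylammonium (2R)-2-(methoxycarbonyl)-2,5-dimethylhex-4-enoate | COC(=O)[C@](C)(CC=C(C)C)C(=O)[O-].C[C@H]([NH3+])c1ccccc1
F3 | step 3 | (2S)-2-(methoxycarbonyl)-2,5-dimethylhex-4-enoic acid | COC(=O)[C@@](C)(CC=C(C)C)C(=O)O
F4 | step 3 | methyl (2R)-2-(chlorocarbonyl)-2,5-dimethylhex-4-enoate | COC(=O)[C@@](C)(CC=C(C)C)C(Cl)=O
F5 | step 3 | methyl (2S)-4-acetyl-2-methyl-2-(3-methylbut-2-en-1-yl)-3,5-dioxooctanoate | COC(=O)[C@@](C)(CC=C(C)C)C(=O)C(C(C)=O)C(=O)CCC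
F6 | step 5 | 1-{3-[(dimethylamino)methyl]-2,4-dihydroxy-6-methoxyphenyl}butan-1-one | CCCC(=O)c1c(O)c(CN(C)C)c(O)cc1OC
F7 | step 5 | 4-butanoyl-5-hydroxy-3-methoxy-6-methylidenecyclohexa-2,4-dien-1-one | CCCC(=O)C1=C(O)C(=C)C(=O)C=C1OC
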